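All constants are made up; the run is a simulation.

Full exchange is impossible in this flask: 0.750 M of incoming ligand would be needed for all the starting complex, and 0.200 M is charged.

starting complex 0.25 M; incoming ligand 0.200 M (in portions, 2); time 15 d; the portions of incoming ligand follow each other after 6.0 min, the first at the start

    complex with one exchanged → decomposed reagent (k1 = 2.39 h⁻¹)
    starting complex + incoming ligand → leaving ligand + complex with one exchanged (k2 = 68.7 L mol⁻¹ h⁻¹)
    complex with one exchanged + incoming ligand → leaving ligand + complex with two exchanged (k3 = 10.0 L mol⁻¹ h⁻¹)
    complex with two exchanged + incoming ligand → leaving ligand + complex with three exchanged (k4 = 88.1 L mol⁻¹ h⁻¹)
    leaving ligand + complex with three exchanged → side product (k5 = 22.3 L mol⁻¹ h⁻¹)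

- the reaction counts as stopped when no species that holds the starting complex changes by six tenths of a point or more over the second half of the time
- run time (flask): 15 d

- at 15 d, what has stopped the reaction, if anything has (it is still moving / forward and back rates have come level / the incoming ligand has run out first / all of the starting complex has reacted)
- how much complex with two exchanged there is at 15 d, in percent of the starting complex charged
- how much side product there is at 15 d, in percent of the starting complex charged

**Minutes.** The first chemist took the end state first. Each exchange uses one incoming ligand and the charge is smaller than the starting complex, so incoming ligand is the limiting reagent and she expected the flask to stop when it reaches zero.

The second chemist asked how far the complex with one exchanged gets. It has two exits: decomposition, and the second exchange, which runs in proportion to the ligand concentration X. He set the decomposition constant over the second-exchange constant, 0.239 M, as X*, the crossover level, the ligand concentration at which the two exits run equally fast. The share going on is then X/(X + X*). Even the whole charge stands below X*, so he put that share under 45.6%.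

The first chemist objected that X does not stay there. At the opening level of starting complex, ligand halves by the first exchange in about 0.0404 h, while the complex with one exchanged halves in 0.290 h by decomposition, so she expected X to fall while that complex still stands.

The meeting scaled the ceiling roughly by that ratio, to a share of 6.34%. Taking 80.0% of the starting complex charged as exchanged once, it committed to 5.07% of the starting complex charged reaching two exchanges or beyond, without splitting that figure.

**Result.** The forecast said the incoming ligand has run out first, with 2.9% complex with two exchanged and 2.6% side product, on the ground that of the complex with one exchanged “most of it decomposes”. The simulation gives the incoming ligand has run out first, with 0% of it left, and 2.97% complex with two exchanged and 2.53% side product, together 5.49% against the 5.07% reckoned.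

In this flask the first two exchanges ran while incoming ligand was there, half the second exchange's turnover being done by 0.169 h. Decomposition of the complex with one exchanged took 66.5% of the starting complex charged, and at 0.750 d the starting complex stood at 28.0%.

A second flask holds 0.10 M of starting complex and the same ligand charge. In that flask one exchange on each complex leaves 0.100 M of ligand, so X/(X + X*) at that level gives about 29.5% of the complex with one exchanged going on. That flask gives 25.7% side product, 74.3% decomposed reagent and 0% complex with two exchanged.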